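Ring C of the upper epigallocatechin gallate unit (O1–C2–C3–C4–C4a–C8a) is read as the formal [4+2] adduct of an O-aryl oxocarbenium ion (C2=O1–C8a=C4a, built on phloroglucinol ring A) and an (E)-enol gallate C3=C4 attached to C6 of a benzylated, C8-brominated gallocatechin. One chiral-acid-catalysed oxa-Povarov reaction unites the two halves, forms C2–C3 and C4–C4a, closes ring C and sets C2, C3 and C4. It exploits the doubly benzylic C4, whose cation is stabilised by the lower ring A and bridged by the 3-O-galloyl group. The precursors are an α-acetoxybenzyl aryl ether and a β-galloyloxystyrene; global hydrogenolysis ends the route.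

Key step: step 8

Remark on the chemistry: the target is read as epigallocatechin-3-O-gallate-(4β→6)-gallocatechin. The upper unit is 2R,3R,4S (2,3-cis, 3,4-trans) and the lower unit is 2R,3S (2,3-trans). (+)-Gallocatechin, 3,4,5-tris(benzyloxy)benzoic acid and 3,5-bis(benzyloxy)phenol are taken as commercial.

Step 1
Reactants: 1 (+)-gallocatechin
Product: 2 (2R,3S)-3,5,7-tris(benzyloxy)-2-[3,4,5-tris(benzyloxy)phenyl]chromane
Conditions: NaH (7 equiv), BnBr (6.6 equiv), DMF, −20 °C → rt, argon
Reagents that add atoms: benzyl bromide, BrCc1ccccc1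
Why: Williamson etherification of the five phenols and the C3 alcohol should proceed without touching C2 or C3, since the cold, oxygen-free conditions suppress pyrogallol oxidation and base-induced epimerisation.

Step 2
Reactants: 2 hexa-O-benzyl gallocatechin
Product: 3 (2R,3S)-3,5,7-tris(benzyloxy)-8-bromo-2-[3,4,5-tris(benzyloxy)phenyl]chromane
Conditions: NBS (1.0 equiv), CH2Cl2, −78 °C → rt
Reagents that add atoms: N-bromosuccinimide, O=C1CCC(=O)N1Br
Why: electrophilic aromatic bromination of benzylated flavan-3-ols is expected at C8, the most nucleophilic position of ring A, and the bromine then blocks C8 for all later cationic chemistry.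

Step 3
Reactants: 3 8-bromide
Product: 4 (2R,3S)-3,5,7-tris(benzyloxy)-8-bromo-2-[3,4,5-tris(benzyloxy)phenyl]chromane-6-carbaldehyde
Conditions: POCl3, DMF, ClCH2CH2Cl, 0 → 70 °C; then H2O
Reagents that add atoms: N,N-dimethylformamide, CN(C)C=O; water, O
Why: Vilsmeier–Haack formylation should take place at C6, the only free and still strongly activated position of ring A (two ortho oxygens and one para oxygen).

Step 4
Reactants: 4 6-carbaldehyde
Product: 6 potassium trifluoro{(E)-2-[(2R,3S)-3,5,7-tris(benzyloxy)-8-bromo-2-(3,4,5-tris(benzyloxy)phenyl)chroman-6-yl]ethenyl}borate, via (E)-alkenyl pinacol boronate 5 (not isolated)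
Conditions: CrCl2 (8 equiv), LiI (4 equiv), Cl2CHBpin (2 equiv), THF, rt; then aq. KHF2, MeOH/acetone, rt
Reagents that add atoms: 2-(dichloromethyl)-4,4,5,5-tetramethyl-1,3,2-dioxaborolane, ClC(Cl)B1OC(C)(C)C(C)(C)O1; potassium hydrogen difluoride, [K+].F[H-]F
Why: Takai–Utimoto olefination with the geminal dichromium boryl reagent should give the (E)-alkenylboronate through the usual anti-elimination, CrCl2 leaves the aryl bromide untouched, and KHF2 converts the boronate into the trifluoroborate.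

Step 5
Reactants: 6 potassium (E)-alkenyltrifluoroborate; 7 3,4,5-tris(benzyloxy)benzoic acid
Product: 8 (E)-2-[(2R,3S)-3,5,7-tris(benzyloxy)-8-bromo-2-(3,4,5-tris(benzyloxy)phenyl)chroman-6-yl]ethenyl 3,4,5-tris(benzyloxy)benzoate
Conditions: CuBr (20 mol%), DMAP, 4 Å MS, O2 (1 atm), CH2Cl2/MeCN, 40 °C
Reagents that add atoms: none
Why: copper-catalysed oxidative C–O coupling (Chan–Lam type) of alkenyltrifluoroborates with carboxylic acids should give the enol ester with retention of the (E) geometry.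

Step 6
Reactants: 9 3,5-bis(benzyloxy)phenol; 7 3,4,5-tris(benzyloxy)benzoic acid
Product: 10 3,5-bis(benzyloxy)phenyl 3,4,5-tris(benzyloxy)benzoate
Conditions: DCC, DMAP (cat.), CH2Cl2, 0 °C → rt
Reagents that add atoms: none
Why: Steglich esterification of a phenol with an aromatic acid is routine and creates the C2–O1 connection of the future ring C at the ester oxidation level.

Step 7
Reactants: 10 aryl ester
Product: 12 [3,5-bis(benzyloxy)phenoxy][3,4,5-tris(benzyloxy)phenyl]methyl acetate (racemic), via aluminium hemiacetal 11 (not isolated)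
Conditions: iBu2AlH (1.1 equiv), CH2Cl2, −78 °C; then pyridine, DMAP, Ac2O, −78 → −20 °C
Reagents that add atoms: acetic anhydride, CC(=O)OC(C)=O
Why: reductive acetylation of an ester, in which a single hydride addition at −78 °C gives the aluminium hemiacetal 11 and in situ O-acetylation traps it as the α-acetoxy ether before it can collapse.

Step 8
Reactants: 8 (E)-enol gallate; 12 α-acetoxybenzyl aryl ether
Product: 15 tetradeca-O-benzyl-8-bromo-epigallocatechin-3-O-gallate-(4β→6)-gallocatechin (upper unit 2R,3R with the flavanyl group at C4 trans to the 3-O-galloyl group; lower unit 2R,3S with bromine at its C8), via O-aryl oxocarbenium ion 13 (not isolated), via C4 benzylic cation 14 (not isolated)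
Conditions: 3,3'-bis(2,4,6-triisopropylphenyl)-1,1'-binaphthalene-2,2'-diyl N-triflylphosphoramide (10 mol%), 5 Å MS, toluene/CH2Cl2, −60 → −30 °C, slow addition of 12
Reagents that add atoms: none
Why: Proposed new method: the acid ionises 12 by loss of acetic acid (acetate is the only leaving group whose departure leaves an oxygen-stabilised cation) to the (E)-oxocarbenium ion 13, paired with the chiral phosphoramide anion; the enol ester 8, polarised by its trioxygenated aryl group, attacks C2 of 13 through its galloyloxy-bearing carbon (C2–C3 bond), and the C4 cation 14, bridged by the galloyl carbonyl as a dioxolanylium ion, is taken by the ortho carbon of ring A (C4–C4a bond) before loss of a proton returns the acid. The closest known reaction type is the SnCl4-promoted oxa-Povarov reaction of O-aryl oxocarbenium ions with styrenes, and chiral phosphoric acids are known to control the aza-Povarov reaction of enecarbamates; new here are the β-acyloxystyrene partner and chiral-anion control of the oxa variant. Ring C closes as a formal inverse-electron-demand [4+2] cycloaddition, in the stepwise limit a six-membered Friedel–Crafts closure that is endo to the arene π bond and exo-tet at C4. C2 is set by the chiral anion, which shields one face of 13; C3 is set relative to C2 by the endo position of the galloyloxy group, which the (E)-alkene imposes because the di-ortho-substituted flavanyl group cannot lie under the oxadiene (2,3-cis); C4 is set trans to O3 by suprafacial addition to the (E)-alkene or, stepwise, by anti opening of the trans-dioxolanylium ion. The step needs facial selectivity at C2 that does not depend on the remote lower-unit stereocentres, so the catalyst enantiomer that delivers 2R would be fixed by a screen of both antipodes. It also needs alkene attack to outrun arene attack on 13, which the bromine at C8 of the lower unit, the two equivalent ortho positions of the 3,5-bis(benzyloxy)phenoxy ring and the slow addition of 12 should secure.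

Step 9
Reactants: 15 protected dimer
Product: 16 epigallocatechin-3-O-gallate-(4β→6)-gallocatechin (target)
Conditions: H2 (1 atm), Pd(OH)2/C, Et3N (2 equiv), THF/MeOH/H2O, rt; then dilute HCl to pH 4, Sephadex LH-20
Reagents that add atoms: none
Why: catalytic hydrogenolysis should remove all fourteen benzyl ethers and the aryl bromide (hydrodebromination, HBr taken up by Et3N) while the gallate ester, the C2–O1 bonds and the five stereocentres remain untouched.

Compound list
1 | (+)-gallocatechin, (2R,3S)-2-(3,4,5-trihydroxyphenyl)chromane-3,5,7-triol | Oc1cc2c(c(O)c1)C[C@H](O)[C@@H](c1cc(O)c(O)c(O)c1)O2 | starting material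
2 | (2R,3S)-3,5,7-tris(benzyloxy)-2-[3,4,5-tris(benzyloxy)phenyl]chromane | c1ccccc1COc1cc2c(c(OCc3ccccc3)c1)C[C@H](OCc1ccccc1)[C@@H](c1cc(OCc3ccccc3)c(OCc3ccccc3)c(OCc3ccccc3)c1)O2 | intermediate
3 | (2R,3S)-3,5,7-tris(benzyloxy)-8-bromo-2-[3,4,5-tris(benzyloxy)phenyl]chromane | c1ccccc1COc1c(Br)c2c(c(OCc3ccccc3)c1)C[C@H](OCc1ccccc1)[C@@H](c1cc(OCc3ccccc3)c(OCc3ccccc3)c(OCc3ccccc3)c1)O2 | intermediate
4 | (2R,3S)-3,5,7-tris(benzyloxy)-8-bromo-2-[3,4,5-tris(benzyloxy)phenyl]chromane-6-carbaldehyde | c1ccccc1COc1c(Br)c2c(c(OCc3ccccc3)c1C=O)C[C@H](OCc1ccccc1)[C@@H](c1cc(OCc3ccccc3)c(OCc3ccccc3)c(OCc3ccccc3)c1)O2 | intermediate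
5 | 6-[(E)-2-(4,4,5,5-tetramethyl-1,3,2-dioxaborolan-2-yl)ethenyl] derivative of 3 (not isolated) | c1ccccc1COc1c(Br)c2c(c(OCc3ccccc3)c1/C=C/B1OC(C)(C)C(C)(C)O1)C[C@H](OCc1ccccc1)[C@@H](c1cc(OCc3ccccc3)c(OCc3ccccc3)c(OCc3ccccc3)c1)O2 | intermediate
6 | potassium trifluoro{(E)-2-[(2R,3S)-3,5,7-tris(benzyloxy)-8-bromo-2-(3,4,5-tris(benzyloxy)phenyl)chroman-6-yl]ethenyl}borate | c1ccccc1COc1c(Br)c2c(c(OCc3ccccc3)c1/C=C/[B-](F)(F)F)C[C@H](OCc1ccccc1)[C@@H](c1cc(OCc3ccccc3)c(OCc3ccccc3)c(OCc3ccccc3)c1)O2.[K+] | intermediate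
7 | 3,4,5-tris(benzyloxy)benzoic acid | OC(=O)c1cc(OCc2ccccc2)c(OCc2ccccc2)c(OCc2ccccc2)c1 | starting material
8 | (E)-2-[(2R,3S)-3,5,7-tris(benzyloxy)-8-bromo-2-(3,4,5-tris(benzyloxy)phenyl)chroman-6-yl]ethenyl 3,4,5-tris(benzyloxy)benzoate | c1ccccc1COc1c(Br)c2c(c(OCc3ccccc3)c1/C=C/OC(=O)c1cc(OCc3ccccc3)c(OCc3ccccc3)c(OCc3ccccc3)c1)C[C@H](OCc1ccccc1)[C@@H](c1cc(OCc3ccccc3)c(OCc3ccccc3)c(OCc3ccccc3)c1)O2 | intermediate
9 | 3,5-bis(benzyloxy)phenol | Oc1cc(OCc2ccccc2)cc(OCc2ccccc2)c1 | starting material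
10 | 3,5-bis(benzyloxy)phenyl 3,4,5-tris(benzyloxy)benzoate | O=C(Oc1cc(OCc2ccccc2)cc(OCc2ccccc2)c1)c1cc(OCc2ccccc2)c(OCc2ccccc2)c(OCc2ccccc2)c1 | intermediate
11 | diisobutylaluminium hemiacetal of 10 (not isolated) | CC(C)C[Al](CC(C)C)OC(Oc1cc(OCc2ccccc2)cc(OCc2ccccc2)c1)c1cc(OCc2ccccc2)c(OCc2ccccc2)c(OCc2ccccc2)c1 | intermediate
12 | [3,5-bis(benzyloxy)phenoxy][3,4,5-tris(benzyloxy)phenyl]methyl acetate (racemic) | CC(=O)OC(Oc1cc(OCc2ccccc2)cc(OCc2ccccc2)c1)c1cc(OCc2ccccc2)c(OCc2ccccc2)c(OCc2ccccc2)c1 | intermediate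
13 | (E)-[3,5-bis(benzyloxy)phenyl][3,4,5-tris(benzyloxy)benzylidene]oxonium ion, paired with the chiral phosphoramide anion (not isolated) | C(c1ccccc1)Oc1cc(/C=[O+]/c2cc(OCc3ccccc3)cc(OCc3ccccc3)c2)cc(OCc2ccccc2)c1OCc1ccccc1 | intermediate
14 | C4 benzylic cation after C2–C3 bond formation, open form of the galloyl-bridged dioxolanylium ion (not isolated) | O=C(O[C@H]([CH+]c1c(OCc4ccccc4)c(Br)c2c(c1OCc4ccccc4)C[C@H](OCc4ccccc4)[C@@H](c1cc(OCc4ccccc4)c(OCc4ccccc4)c(OCc4ccccc4)c1)O2)[C@@H](c1cc(OCc4ccccc4)c(OCc4ccccc4)c(OCc4ccccc4)c1)Oc1cc(OCc4ccccc4)cc(OCc4ccccc4)c1)c1cc(OCc4ccccc4)c(OCc4ccccc4)c(OCc4ccccc4)c1 | intermediate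
15 | tetradeca-O-benzyl-8-bromo-epigallocatechin-3-O-gallate-(4β→6)-gallocatechin (bromine at C8 of the lower unit) | O=C(O[C@@H]1[C@@H](c2c(OCc4ccccc4)c(Br)c3c(c2OCc4ccccc4)C[C@H](OCc4ccccc4)[C@@H](c2cc(OCc4ccccc4)c(OCc4ccccc4)c(OCc4ccccc4)c2)O3)c2c(OCc4ccccc4)cc(OCc4ccccc4)cc2O[C@@H]1c1cc(OCc4ccccc4)c(OCc4ccccc4)c(OCc4ccccc4)c1)c1cc(OCc4ccccc4)c(OCc4ccccc4)c(OCc4ccccc4)c1 | intermediate
16 | epigallocatechin-3-O-gallate-(4β→6)-gallocatechin, (2R,3R,4S)-5,7-dihydroxy-4-[(2R,3S)-3,5,7-trihydroxy-2-(3,4,5-trihydroxyphenyl)chroman-6-yl]-2-(3,4,5-trihydroxyphenyl)chroman-3-yl 3,4,5-trihydroxybenzoate | O=C(O[C@@H]1[C@@H](c2c(O)cc3c(c2O)C[C@H](O)[C@@H](c2cc(O)c(O)c(O)c2)O3)c2c(O)cc(O)cc2O[C@@H]1c1cc(O)c(O)c(O)c1)c1cc(O)c(O)c(O)c1 | target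

Total step count: 9. Longest linear sequence: 7 steps (steps 1, 2, 3, 4, 5, 8, 9); steps 6 and 7 form the second branch.

Steps most likely to fail

Step 8. The oxocarbenium ion 13 may be consumed by Friedel–Crafts attack of the benzyloxy-substituted arenes instead of alkene addition. The large ion pair may also give poor facial selectivity, or the endo/exo preference may turn over to the 2,3-trans series. The fallback uses the established electrophile–nucleophile coupling of flavan units and sets out from bromide 3. Commercial (−)-epigallocatechin gallate, O=C(O[C@@H]1Cc2c(O)cc(O)cc2O[C@@H]1c1cc(O)c(O)c(O)c1)c1cc(O)c(O)c(O)c1, would be benzylated (BnBr, K2CO3, DMF, 0 °C → rt, argon) to octa-O-benzyl epigallocatechin gallate F1. DDQ and 2-ethoxyethanol in CH2Cl2 would then oxidise C4 of F1 to give the 4β-(2-ethoxyethoxy) ether F2. Treatment of F2 and 3 with TMSOTf in CH2Cl2 at −78 °C should give 15, because C6 is the only free nucleophilic carbon of 3 and the C4 cation is attacked trans to the participating 3-O-galloyl group. The route is rejoined at 15 and step 9 follows unchanged.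

Step 7. The aluminium hemiacetal 11 may collapse with loss of the aryloxide before acetylation, and the liberated aldehyde may be over-reduced. The fallback sets out from phenol 9. Commercial 3,4,5-tris(benzyloxy)benzaldehyde, O=Cc1cc(OCc2ccccc2)c(OCc2ccccc2)c(OCc2ccccc2)c1, would add acetyl chloride (cat. ZnCl2, CH2Cl2, 0 °C) to give chloro[3,4,5-tris(benzyloxy)phenyl]methyl acetate F3. O-Alkylation of 9 with F3 (Cs2CO3, MeCN, 0 °C), an acyloxyalkylation of a phenol, should then give 12, where the route is rejoined.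

Step 5. The electron-rich styryl borate 6 may undergo protodeboronation or oxidative homocoupling, and transfer of the hindered carboxylate to copper may be slow. The fallback sets out from aldehyde 4. Wittig methoxymethylenation (Ph3PCH2OMe chloride, KN(SiMe3)2, THF, 0 °C) would give the methyl enol ether F4 as an E/Z mixture. Mild hydrolysis (aq. HCl, THF, rt) would give the arylacetaldehyde F5. Acid 7 would be converted with oxalyl chloride and catalytic DMF into 3,4,5-tris(benzyloxy)benzoyl chloride F6. O-Acylation of the enolate of F5 with F6 (Et3N, DMAP, CH2Cl2, 0 °C) should give enol ester 8, with the (E) isomer expected to be favoured because the di-ortho-substituted aryl group disfavours the (Z) form. The (Z) isomer would be removed by chromatography and the route is rejoined at 8.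

Further compounds
F1 | step 8 | octa-O-benzyl-(−)-epigallocatechin gallate | O=C(O[C@@H]1Cc2c(OCc3ccccc3)cc(OCc3ccccc3)cc2O[C@@H]1c1cc(OCc3ccccc3)c(OCc3ccccc3)c(OCc3ccccc3)c1)c1cc(OCc3ccccc3)c(OCc3ccccc3)c(OCc3ccccc3)c1
F2 | step 8 | 4β-(2-ethoxyethoxy)-octa-O-benzyl-epigallocatechin gallate | O=C(O[C@@H]1[C@@H](OCCOCC)c2c(OCc3ccccc3)cc(OCc3ccccc3)cc2O[C@@H]1c1cc(OCc3ccccc3)c(OCc3ccccc3)c(OCc3ccccc3)c1)c1cc(OCc3ccccc3)c(OCc3ccccc3)c(OCc3ccccc3)c1
F3 | step 7 | chloro[3,4,5-tris(benzyloxy)phenyl]methyl acetate | CC(=O)OC(Cl)c1cc(OCc2ccccc2)c(OCc2ccccc2)c(OCc2ccccc2)c1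
F4 | step 5 | (2R,3S)-3,5,7-tris(benzyloxy)-8-bromo-6-(2-methoxyethenyl)-2-[3,4,5-tris(benzyloxy)phenyl]chromane (E/Z mixture) | c1ccccc1COc1c(Br)c2c(c(OCc3ccccc3)c1C=COC)C[C@H](OCc1ccccc1)[C@@H](c1cc(OCc3ccccc3)c(OCc3ccccc3)c(OCc3ccccc3)c1)O2
F5 | step 5 | 2-[(2R,3S)-3,5,7-tris(benzyloxy)-8-bromo-2-(3,4,5-tris(benzyloxy)phenyl)chroman-6-yl]acetaldehyde | c1ccccc1COc1c(Br)c2c(c(OCc3ccccc3)c1CC=O)C[C@H](OCc1ccccc1)[C@@H](c1cc(OCc3ccccc3)c(OCc3ccccc3)c(OCc3ccccc3)c1)O2
F6 | step 5 | 3,4,5-tris(benzyloxy)benzoyl chloride | ClC(=O)c1cc(OCc2ccccc2)c(OCc2ccccc2)c(OCc2ccccc2)c1
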